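**Retrosynthetic overview**
1. Target 21 ⇐ diol 20 by a 1,2 O5'→O4' angeloyl shift; 20 ⇐ ketol 19 by hydroxyl-directed anti reduction of the C2' ketone.
2. Key disconnection C3'–C4': Ipc-boron aldol of the fully functionalised C2' methyl ketone 14 (C3' nucleophile) with aldehyde 16 (C4' electrophile), which brings in the second angelate parked on O5'.
3. Enabling feature: oxygenated C2' lies between the fully substituted sp2 C1' (exocyclic methylene) and C3', so at the ketone level C3' is the only enolisable carbon. C4' bears O and the quaternary C5', so it can be a non-enolisable aldehyde, and the vicinal O4'/O5' pair lets the ester move through a five-membered orthoester.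
4. 14 ⇐ chlorohydrin diester 10 (ene chlorination of the isopropenyl group, N-oxide oxidation, methyl addition, oxidation); 10 ⇐ (S)-carvone (α'-hydroxylation, Mitsunobu inversion, Luche reduction, OH-directed epoxidation, angeloylation, trans-diaxial chloride opening).
5. Rings: the cyclohexane is carvone's own; the only ring formed is the temporary C3–C4 oxirane (step 4), opened in step 6. No protecting groups are used.

Key step: step 12

Remark: target locants are used from compound 5 on: ring C1 (side chain), C2 (CH2), C3 (Cl), C4 (CH3, OH), C5 (OAng), C6 (OAc); side chain C1' (=CH2), C2' (OH), C3' (CH2), C4' (OAng), C5' (CMe2OH). Carvone C5/C1/C6 = target C1/C5/C6; Ang = (Z)-2-methylbut-2-enoyl.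
Assumption: (S)-(+)-carvone, angelic acid and 2-bromo-2-methylpropanal are bought.

**Step 1**
Reactants: 1 (S)-(+)-carvone
Product: 3 (5R,6R)-6-hydroxycarvone (OH trans to isopropenyl), via sodium dienolate 2 (not isolated)
Conditions: NaHMDS, THF, −78 °C; then 2-(phenylsulfonyl)-3-phenyloxaziridine, −78 °C; aq. NH4Cl
Reagents that add atoms: 2-(phenylsulfonyl)-3-phenyloxaziridine (Davis reagent), O=S(=O)(c1ccccc1)N1OC1c1ccccc1
Why: Davis α'-hydroxylation of the kinetic cross-conjugated enolate; the oxaziridine should attack C6 anti to the adjacent C5 isopropenyl group, setting the trans (6R) carbinol.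

**Step 2**
Reactants: 3 (5R,6R)-6-hydroxycarvone
Product: 4 (5R,6S)-6-acetoxycarvone (OAc cis to isopropenyl)
Conditions: AcOH, PPh3, DIAD, toluene, 0 °C → rt
Reagents that add atoms: acetic acid, CC(=O)O
Why: Mitsunobu esterification; SN2 displacement of the activated hydroxyl by acetate at the carbonyl-activated C6 should invert it to the cis (6S) acetate with no strong base present.

**Step 3**
Reactants: 4 (5R,6S)-6-acetoxycarvone
Product: 5 (1R,5R,6S)-6-acetoxy-4-methyl-1-(prop-1-en-2-yl)cyclohex-3-en-5-ol (isopropenyl, OAc and OH all cis)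
Conditions: NaBH4, CeCl3·7H2O, MeOH, −78 °C; acetone then AcOH quench at −78 °C
Reagents that add atoms: none
Why: Luche 1,2-reduction; hydride should add axially, anti to the pseudo-axial C6 acetoxy group (Felkin–Anh and sterics agree), giving the equatorial C5 alcohol cis to both neighbours, and the cold acidic quench guards against O6→O5 acetyl migration.

**Step 4**
Reactants: 5 all-cis hydroxy acetate
Product: 6 (1R,3R,4S,5S,6S)-6-acetoxy-3,4-epoxy-4-methyl-1-(prop-1-en-2-yl)cyclohexan-5-ol (epoxide cis to OH)
Conditions: VO(acac)2 (cat.), t-BuOOH, CH2Cl2, 0 °C → rt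
Reagents that add atoms: tert-butyl hydroperoxide, CC(C)(C)OO
Why: Vanadium-catalysed epoxidation directed by the allylic C5 hydroxyl; oxygen is delivered to the C3=C4 alkene on the hydroxyl face (sets C3 and C4), and the undirected isopropenyl alkene is left alone.

**Step 5**
Reactants: 6 epoxy alcohol; 7 angelic acid
Product: 9 (1R,3R,4R,5S,6S)-6-acetoxy-3,4-epoxy-4-methyl-1-(prop-1-en-2-yl)cyclohexan-5-yl angelate, via mixed anhydride 8 (not isolated)
Conditions: 7, 2,4,6-trichlorobenzoyl chloride, Et3N, toluene, rt; then 6, 80 °C (no DMAP)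
Reagents that add atoms: none
Why: Yamaguchi-type mixed-anhydride acylation, the established way to make angelates without Z→E isomerisation; C5–OH is the only free hydroxyl, and omitting DMAP limits acetyl migration from O6.

**Step 6**
Reactants: 9 epoxy angelate
Product: 10 (1R,3S,4S,5S,6S)-6-acetoxy-5-angeloyloxy-3-chloro-4-methyl-1-(prop-1-en-2-yl)cyclohexan-4-ol
Conditions: LiCl, AcOH, THF, rt
Reagents that add atoms: lithium chloride, [Li+].[Cl-]
Why: Nucleophilic epoxide opening to a halohydrin; chloride should attack secondary C3 with inversion in the trans-diaxial (Fürst–Plattner) mode of the conformer with C1 equatorial, while the C5 acyloxy group disfavours cationic opening at tertiary C4, so C3 (S) is set and C4 keeps its oxygen.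

**Step 7**
Reactants: 10 chlorohydrin diester
Product: 11 the 1-(3-chloroprop-1-en-2-yl) analogue of 10 (allylic chloride)
Conditions: Ca(OCl)2, solid CO2, CH2Cl2/H2O, 0 °C
Reagents that add atoms: calcium hypochlorite, [Ca+2].[O-]Cl.[O-]Cl
Why: Ene-type allylic chlorination of a 1,1-disubstituted alkene by HOCl (the reaction known on carvone itself); the isopropenyl group is the only electron-rich alkene left, the angelate C=C being conjugated.

**Step 8**
Reactants: 11 allylic chloride
Product: 12 the 1-(3-oxoprop-1-en-2-yl) analogue of 10 (α-substituted acrolein)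
Conditions: N-methylmorpholine N-oxide, NaI (cat.), 4 Å MS, MeCN, 40 °C
Reagents that add atoms: N-methylmorpholine N-oxide, C[N+]1([O-])CCOCC1
Why: N-oxide (Kornblum/Ganem-type) oxidation of an allylic halide; iodide-assisted SN2 by the N-oxide oxygen and loss of N-methylmorpholine give the enal under near-neutral conditions that spare the esters and the chlorohydrin.

**Step 9**
Reactants: 12 enal
Product: 13 the 1-(3-hydroxybut-1-en-2-yl) analogue of 10 (both C2' epimers)
Conditions: MeTi(OiPr)3, THF, −40 → 0 °C
Reagents that add atoms: methyltitanium triisopropoxide, C[Ti](OC(C)C)(OC(C)C)OC(C)C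
Why: Reetz organotitanium addition; MeTi(OiPr)3 adds to aldehydes but not to esters, and the unselective new carbinol centre is erased in step 10.

**Step 10**
Reactants: 13 allylic alcohol (epimers)
Product: 14 the 1-(3-oxobut-1-en-2-yl) analogue of 10 (α-methylene methyl ketone)
Conditions: Dess–Martin periodinane, CH2Cl2, 0 °C → rt
Reagents that add atoms: none
Why: Dess–Martin oxidation of the secondary allylic alcohol; tertiary alcohol, esters and alkyl chloride are inert, and both epimers converge on one ketone.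

**Step 11**
Reactants: 15 2-bromo-2-methylpropanal; 7 angelic acid
Product: 16 2-methyl-1-oxopropan-2-yl (Z)-2-methylbut-2-enoate
Conditions: Cs2CO3, DMF, 0 °C → rt
Reagents that add atoms: none
Why: Carboxylate substitution of a tertiary α-bromo aldehyde; the tertiary angelate is made by O-alkylation, not acylation, so the Z geometry is not put at risk.

**Step 12 (key step)**
Reactants: 14 methyl ketone; 16 aldehyde
Product: 19 (4'R)-β-hydroxy ketone (C2' ketone, C4'–OH, angelate still on O5'; ring as in 10), via dienyl borinate 17 (not isolated), via borinate aldolate 18 (not isolated)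
Conditions: (−)-Ipc2BCl, Et3N, Et2O, 0 °C; then 16, −78 → −20 °C; MeOH, pH 7 buffer, 30% H2O2, 0 °C
Reagents that add atoms: none
Why: Et3N/(−)-Ipc2BCl enolises the only enolisable position of 14 (the C3' methyl) to dienyl borinate 17, which adds to the non-enolisable aldehyde 16 through a closed six-membered Zimmerman–Traxler transition state to give aldolate 18 and, after buffered oxidative work-up, 19. The closest known reaction is the Paterson Ipc-boron aldol of methyl ketones with aldehydes. No ring is closed; the only cyclic array is the boron chair, which is cleaved on work-up. The single new stereocentre, C4' (R), is set by the isopinocampheyl ligands: the (−)-reagent is chosen on the recalled sense for methyl-ketone Ipc borinates (Si-face attack with the (+)-reagent), so it should expose the aldehyde Re face, and the ring stereocentres are too remote to interfere. The step needs regioselective enolisation (C1' is fully substituted, and esters are not enolised by chloroborane/amine), chemoselectivity (boron enolates tolerate esters, alkyl chloride and the transiently borinated tertiary hydroxyl) and retention of the angelate on O5' (the boron-bound aldolate oxygen is too weakly nucleophilic to attack the hindered tertiary ester at low temperature, and work-up stays at pH 7).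

**Step 13**
Reactants: 19 β-hydroxy ketone
Product: 20 (2'R,4'R)-anti-diol (angelate on O5')
Conditions: Me4NBH(OAc)3, MeCN/AcOH (1:1), −25 °C; aq. Rochelle salt
Reagents that add atoms: none
Why: Evans–Saksena reduction; the C4' hydroxyl binds the triacetoxyborohydride and delivers hydride intramolecularly to C2' through a chair transition state, which should set C2' (R) anti to the C4' oxygen with 1,2-reduction only.

**Step 14**
Reactants: 20 anti-diol
Product: 21 CNP0124048.1 (target)
Conditions: DBU (0.1 equiv), CH2Cl2, 0 °C, monitored; AcOH quench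
Reagents that add atoms: none
Why: Base-catalysed 1,2 O→O acyl migration through a five-membered cyclic orthoester; the angeloyl group should move from the hindered tertiary O5' to the adjacent secondary O4', the six-membered shift on to O2' being slower, and no stereocentre is touched.

**Compound list**
1 | (S)-(+)-carvone | C=C(C)[C@H]1CC=C(C)C(=O)C1 | starting material
2 | sodium dienolate of carvone | C=C(C)[C@H]1CC=C(C)C([O-])=C1.[Na+] | intermediate
3 | (5R,6R)-6-hydroxycarvone | C=C(C)[C@H]1CC=C(C)C(=O)[C@@H]1O | intermediate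
4 | (5R,6S)-6-acetoxycarvone | C=C(C)[C@H]1CC=C(C)C(=O)[C@H]1OC(C)=O | intermediate
5 | (1R,5R,6S)-6-acetoxy-4-methyl-1-(prop-1-en-2-yl)cyclohex-3-en-5-ol | C=C(C)[C@H]1CC=C(C)[C@@H](O)[C@H]1OC(C)=O | intermediate
6 | (1R,3R,4S,5S,6S)-6-acetoxy-3,4-epoxy-4-methyl-1-(prop-1-en-2-yl)cyclohexan-5-ol | C=C(C)[C@H]1C[C@H]2O[C@@]2(C)[C@@H](O)[C@H]1OC(C)=O | intermediate
7 | angelic acid, (Z)-2-methylbut-2-enoic acid | C/C=C(/C)C(=O)O | starting material
8 | angelic 2,4,6-trichlorobenzoic anhydride | C/C=C(/C)C(=O)OC(=O)c1c(Cl)cc(Cl)cc1Cl | intermediate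
9 | 5-O-angelate of 6, (1R,3R,4R,5S,6S) | C=C(C)[C@H]1C[C@H]2O[C@@]2(C)[C@@H](OC(=O)/C(C)=C\C)[C@H]1OC(C)=O | intermediate
10 | (1R,3S,4S,5S,6S)-6-acetoxy-5-angeloyloxy-3-chloro-4-methyl-1-(prop-1-en-2-yl)cyclohexan-4-ol | C=C(C)[C@H]1C[C@H](Cl)[C@@](C)(O)[C@@H](OC(=O)/C(C)=C\C)[C@H]1OC(C)=O | intermediate
11 | 1-(3-chloroprop-1-en-2-yl) analogue of 10 | C=C(CCl)[C@H]1C[C@H](Cl)[C@@](C)(O)[C@@H](OC(=O)/C(C)=C\C)[C@H]1OC(C)=O | intermediate
12 | 1-(3-oxoprop-1-en-2-yl) analogue of 10 | C=C(C=O)[C@H]1C[C@H](Cl)[C@@](C)(O)[C@@H](OC(=O)/C(C)=C\C)[C@H]1OC(C)=O | intermediate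
13 | 1-(3-hydroxybut-1-en-2-yl) analogue of 10, C2' epimers | C=C(C(C)O)[C@H]1C[C@H](Cl)[C@@](C)(O)[C@@H](OC(=O)/C(C)=C\C)[C@H]1OC(C)=O | intermediate
14 | 1-(3-oxobut-1-en-2-yl) analogue of 10 | C=C(C(C)=O)[C@H]1C[C@H](Cl)[C@@](C)(O)[C@@H](OC(=O)/C(C)=C\C)[C@H]1OC(C)=O | intermediate
15 | 2-bromo-2-methylpropanal | CC(C)(Br)C=O | starting material
16 | 2-methyl-1-oxopropan-2-yl (Z)-2-methylbut-2-enoate | CC(C)(C=O)OC(=O)/C(C)=C\C | intermediate
17 | diisopinocampheylboron dienolate of 14 | C=C(OB([C@@H]1C[C@@H]2C[C@H]([C@H]1C)C2(C)C)[C@@H]1C[C@@H]2C[C@H]([C@H]1C)C2(C)C)C(=C)[C@H]1C[C@H](Cl)[C@@](C)(O)[C@@H](OC(=O)/C(C)=C\C)[C@H]1OC(C)=O | intermediate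
18 | 4'-O-diisopinocampheylboryl aldolate of 19 | C=C(C(=O)C[C@@H](OB([C@@H]1C[C@@H]2C[C@H]([C@H]1C)C2(C)C)[C@@H]1C[C@@H]2C[C@H]([C@H]1C)C2(C)C)C(C)(C)OC(=O)/C(C)=C\C)[C@H]1C[C@H](Cl)[C@@](C)(O)[C@@H](OC(=O)/C(C)=C\C)[C@H]1OC(C)=O | intermediate
19 | (4'R)-4'-hydroxy-2'-oxo-5'-O-angeloyl aldol adduct | C=C(C(=O)C[C@@H](O)C(C)(C)OC(=O)/C(C)=C\C)[C@H]1C[C@H](Cl)[C@@](C)(O)[C@@H](OC(=O)/C(C)=C\C)[C@H]1OC(C)=O | intermediate
20 | (2'R,4'R)-2',4'-diol with 5'-O-angelate | C=C([C@H](O)C[C@@H](O)C(C)(C)OC(=O)/C(C)=C\C)[C@H]1C[C@H](Cl)[C@@](C)(O)[C@@H](OC(=O)/C(C)=C\C)[C@H]1OC(C)=O | intermediate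
21 | CNP0124048.1 | C=C([C@H](O)C[C@@H](OC(=O)/C(C)=C\C)C(C)(C)O)[C@H]1C[C@H](Cl)[C@@](C)(O)[C@@H](OC(=O)/C(C)=C\C)[C@H]1OC(C)=O | target

**Step count and risks**
Total steps: 14. Longest linear sequence: 13 (steps 1–10, 12–14 from carvone); step 11 is a one-step side branch.

Steps most likely to fail:

1. Step 12. Facial selectivity of Ipc borinates of methyl ketones is only moderate. The aldolate may also pass the angeloyl group on too early and then lose it by β-elimination, or the aldol may close onto the α-methylene ketone by oxa-Michael addition. Fallback: a Lewis-acid-catalysed Mukaiyama aldol that sets out from 14. TMSOTf/Et3N (CH2Cl2, 0 °C) gives the bis-silyl dienol ether F1 (enol silane, tertiary C4–OH also silylated). Addition of F1 to 16 under a chiral N-tosyltryptophan-derived B-butyl oxazaborolidinone (the antipode that opens the aldehyde Re face; EtCN, −78 °C) gives the bis-silyl aldol F2. Dilute acid work-up removes both silyl groups and comes back at 19.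

2. Step 14. The acyl group may migrate further, from O4' to O2' through a six-membered orthoester, or the base may close the trans-diaxial chlorohydrin back to the oxirane. Fallback: sets out from 20. Selective silylation of the allylic C2' hydroxyl (TESCl, imidazole, DMF, −20 °C; the C4' hydroxyl is neopentylic) gives the mono-TES ether F3. The base-mediated shift (DBU cat., or aq. NaHCO3/THF) then has only one acceptor hydroxyl and gives the shifted TES ether F4. HF·pyridine (THF, 0 °C) comes back at 21.

3. Step 2. The activated α-ketol may enolise and epimerise, or eliminate, instead of undergoing SN2 inversion. Fallback: sets out from 1. LDA/TMSCl gives the silyl dienol ether F5; NBS (THF, −78 °C) brominates anti to the isopropenyl group to give (5R,6R)-6-bromocarvone F6; CsOAc/18-crown-6 (toluene, 40 °C) displaces bromide with inversion and comes back at 4.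

**Further compounds**
F1 | step 12 | bis-trimethylsilyl dienol ether of 14 (2'-OTMS diene, 4-OTMS) | C=C(O[Si](C)(C)C)C(=C)[C@H]1C[C@H](Cl)[C@@](C)(O[Si](C)(C)C)[C@@H](OC(=O)/C(C)=C\C)[C@H]1OC(C)=O
F2 | step 12 | 4'-O,4-O-bis(trimethylsilyl) ether of 19 | C=C(C(=O)C[C@@H](O[Si](C)(C)C)C(C)(C)OC(=O)/C(C)=C\C)[C@H]1C[C@H](Cl)[C@@](C)(O[Si](C)(C)C)[C@@H](OC(=O)/C(C)=C\C)[C@H]1OC(C)=O
F3 | step 14 | 2'-O-triethylsilyl ether of 20 | C=C([C@H](O[Si](CC)(CC)CC)C[C@@H](O)C(C)(C)OC(=O)/C(C)=C\C)[C@H]1C[C@H](Cl)[C@@](C)(O)[C@@H](OC(=O)/C(C)=C\C)[C@H]1OC(C)=O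
F4 | step 14 | 2'-O-triethylsilyl ether of 21 | C=C([C@H](O[Si](CC)(CC)CC)C[C@@H](OC(=O)/C(C)=C\C)C(C)(C)O)[C@H]1C[C@H](Cl)[C@@](C)(O)[C@@H](OC(=O)/C(C)=C\C)[C@H]1OC(C)=O
F5 | step 2 | trimethylsilyl dienol ether of carvone | C=C(C)[C@H]1CC=C(C)C(O[Si](C)(C)C)=C1
F6 | step 2 | (5R,6R)-6-bromocarvone | C=C(C)[C@H]1CC=C(C)C(=O)[C@@H]1Br
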